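**Plan**

Ring labels: ring A is the benzo ring of the benzofuran, ring B the dihydrofuran, ring C the pendant 4-hydroxy-3,5-dimethoxyphenyl ring (C1' is its ipso carbon).
Cuts: first the C5–alkenyl bond (Suzuki), then O1–C2 together with C2–C1' (ring B and the ring-C junction in one operation), then C3–CH2O (hydroxymethylation of a ring-A arylacetic acid).
Forward: aldehyde 1 is allylated, homologated to acid 5, attached to an oxazolidinone, hydroxymethylated and taken to lactol 14. Ring C enters as Grignard reagent 17, and 14 + 17 build ring B in step 13. The propenol chain and desilylation follow.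
Enabling feature: C2 carries C1' of ring C, O1 and C3, so a cation at C2 is benzylic and conjugated with the para oxygen of ring C. Ring A holds the O1 phenol ortho to the C3 chain, placed for 5-exo capture.
Stereochemistry: C3 (R) comes from (S)-4-benzyloxazolidin-2-one through a chelated titanium Z-enolate. C2 (S) follows from C3 by trans-selective, reversible capture of the cation. The E alkene comes from boronate 21.

Key step: step 13

Assumption: (S)-4-benzyloxazolidin-2-one and boronate 21 are purchased; lactol 14 is used as its mixture of C2 anomers, which does not matter because C2 passes through planar forms (aldehyde, then cation) before it is fixed in step 13.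

**Route**

Step 1
Reactants: 1 5-bromo-2-hydroxy-3-methoxybenzaldehyde
Product: 2 2-(allyloxy)-5-bromo-3-methoxybenzaldehyde
Conditions: allyl bromide, K2CO3, DMF, rt
Reagents that add atoms: allyl bromide, C=CCBr
Why: Williamson etherification of the acidic ortho-formyl phenol should be clean, and the allyl group is later removable under neutral conditions without touching the aryl bromide.

Step 2
Reactants: 2 2-(allyloxy)-5-bromo-3-methoxybenzaldehyde
Product: 3 2-(allyloxy)-5-bromo-1-methoxy-3-(2-methoxyvinyl)benzene (E/Z mixture)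
Conditions: Ph3P(CH2OMe)Cl, KOtBu, THF, 0 °C → rt
Reagents that add atoms: (methoxymethyl)triphenylphosphonium chloride, COC[P+](c1ccccc1)(c1ccccc1)c1ccccc1.[Cl-]
Why: Wittig methoxymethylenation of an aromatic aldehyde is a standard one-carbon homologation, and the alkene geometry is irrelevant because the enol ether is hydrolysed next.

Step 3
Reactants: 3 2-(allyloxy)-5-bromo-1-methoxy-3-(2-methoxyvinyl)benzene
Product: 4 2-[2-(allyloxy)-5-bromo-3-methoxyphenyl]acetaldehyde
Conditions: 2 M aq. HCl, THF, 50 °C; crude product taken on at once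
Reagents that add atoms: water, O
Why: Acid-catalysed enol ether hydrolysis should unmask the arylacetaldehyde while the aryl allyl ether and the aryl bromide are inert to dilute acid.

Step 4
Reactants: 4 2-[2-(allyloxy)-5-bromo-3-methoxyphenyl]acetaldehyde
Product: 5 2-[2-(allyloxy)-5-bromo-3-methoxyphenyl]acetic acid
Conditions: NaClO2, NaH2PO4, 2-methyl-2-butene, t-BuOH/H2O, 0 °C → rt
Reagents that add atoms: sodium chlorite, [Na+].[O-]Cl=O
Why: Pinnick oxidation converts the aldehyde to the acid chemoselectively, the excess trisubstituted alkene scavenging hypochlorous acid so that the allyl ether and the electron-rich ring are spared.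

Step 5
Reactants: 5 2-[2-(allyloxy)-5-bromo-3-methoxyphenyl]acetic acid
Product: 7 (S)-3-{2-[2-(allyloxy)-5-bromo-3-methoxyphenyl]acetyl}-4-benzyloxazolidin-2-one, via mixed pivalic anhydride 6 (not isolated)
Conditions: PivCl, Et3N, THF, −20 °C; then (S)-4-benzyloxazolidin-2-one, LiCl, −20 °C → rt
Reagents that add atoms: (S)-4-benzyloxazolidin-2-one, O=C1N[C@@H](Cc2ccccc2)CO1
Why: Evans N-acylation through the mixed pivalic anhydride should take place at the less hindered arylacetyl carbonyl under the mild LiCl/amine conditions.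

Step 6
Reactants: 7 (S)-3-{2-[2-(allyloxy)-5-bromo-3-methoxyphenyl]acetyl}-4-benzyloxazolidin-2-one
Product: 9 (S)-3-{(R)-2-[2-(allyloxy)-5-bromo-3-methoxyphenyl]-3-hydroxypropanoyl}-4-benzyloxazolidin-2-one, via trichlorotitanium enolate 8 (not isolated)
Conditions: TiCl4, i-Pr2NEt, CH2Cl2, 0 °C; then s-trioxane, TiCl4, 0 °C
Reagents that add atoms: s-trioxane, C1OCOCO1
Why: In this Evans titanium-enolate hydroxymethylation (aldol addition to formaldehyde released from trioxane by TiCl4), the chelated Z-enolate 8 should be attacked on the face opposite the 4-benzyl group, which sets the future C3 as R.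

Step 7
Reactants: 9 (S)-3-{(R)-2-[2-(allyloxy)-5-bromo-3-methoxyphenyl]-3-hydroxypropanoyl}-4-benzyloxazolidin-2-one
Product: 10 (S)-3-{(R)-2-[2-(allyloxy)-5-bromo-3-methoxyphenyl]-3-(triisopropylsilyloxy)propanoyl}-4-benzyloxazolidin-2-one
Conditions: TIPSOTf, 2,6-lutidine, CH2Cl2, −20 → 0 °C
Reagents that add atoms: triisopropylsilyl trifluoromethanesulfonate, CC(C)[Si](OS(=O)(=O)C(F)(F)F)(C(C)C)C(C)C
Why: Silylation with the silyl triflate and a hindered pyridine base is fast at low temperature and too weakly basic to cause retro-aldol cleavage or epimerisation of the α-aryl imide.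

Step 8
Reactants: 10 (S)-3-{(R)-2-[2-(allyloxy)-5-bromo-3-methoxyphenyl]-3-(triisopropylsilyloxy)propanoyl}-4-benzyloxazolidin-2-one
Product: 11 (S)-2-[2-(allyloxy)-5-bromo-3-methoxyphenyl]-3-(triisopropylsilyloxy)propan-1-ol
Conditions: LiBH4, H2O (1 equiv), Et2O, 0 °C
Reagents that add atoms: none
Why: Reductive cleavage of the N-acyloxazolidinone with LiBH4 attacks the exocyclic carbonyl and releases the auxiliary, and the bulky triisopropylsilyl group should resist migration between the two oxygen arms that now alone define the stereocentre.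

Step 9
Reactants: 11 (S)-2-[2-(allyloxy)-5-bromo-3-methoxyphenyl]-3-(triisopropylsilyloxy)propan-1-ol
Product: 12 (R)-2-[2-(allyloxy)-5-bromo-3-methoxyphenyl]-3-(triisopropylsilyloxy)propanal
Conditions: Dess–Martin periodinane, CH2Cl2, 0 °C → rt; crude product taken on at once
Reagents that add atoms: none
Why: Dess–Martin oxidation is base-free and near neutral, which suits an α-aryl β-silyloxy aldehyde that would enolise or eliminate under basic oxidation conditions.

Step 10
Reactants: 12 (R)-2-[2-(allyloxy)-5-bromo-3-methoxyphenyl]-3-(triisopropylsilyloxy)propanal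
Product: 14 (3R)-5-bromo-7-methoxy-3-[(triisopropylsilyloxy)methyl]-2,3-dihydrobenzofuran-2-ol (both C2 anomers), via hydroxy aldehyde 13 (not isolated)
Conditions: Pd(PPh3)4 (5 mol %), p-TolSO2H, CH2Cl2, rt
Reagents that add atoms: none
Why: Tsuji–Trost deallylation with a sulfinic acid as non-basic allyl acceptor frees the phenol without condensing with the aldehyde or inserting zerovalent palladium into the electron-rich aryl bromide at room temperature, and the phenol then closes onto the aldehyde as a five-membered hemiacetal that protects C3.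

Step 11
Reactants: 15 4-bromo-2,6-dimethoxyphenol
Product: 16 (4-bromo-2,6-dimethoxyphenoxy)triisopropylsilane
Conditions: TIPSOTf, 2,6-lutidine, CH2Cl2, 0 °C → rt
Reagents that add atoms: triisopropylsilyl trifluoromethanesulfonate, CC(C)[Si](OS(=O)(=O)C(F)(F)F)(C(C)C)C(C)C
Why: The silyl triflate is reactive enough to silylate a phenol flanked by two methoxy groups, and the resulting hindered aryl silyl ether tolerates organomagnesium chemistry.

Step 12
Reactants: 16 (4-bromo-2,6-dimethoxyphenoxy)triisopropylsilane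
Product: 17 [3,5-dimethoxy-4-(triisopropylsilyloxy)phenyl]magnesium bromide (titrated THF solution, used as such)
Conditions: Mg turnings (activated with a crystal of I2), THF, 50 °C
Reagents that add atoms: magnesium, [Mg]
Why: Direct magnesium insertion into an aryl bromide with two free ortho positions is ordinary Grignard formation, and the silyloxy group para to the metal cannot undergo silyl migration to carbon.

Step 13
Reactants: 14 (3R)-5-bromo-7-methoxy-3-[(triisopropylsilyloxy)methyl]-2,3-dihydrobenzofuran-2-ol; 17 [3,5-dimethoxy-4-(triisopropylsilyloxy)phenyl]magnesium bromide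
Product: 20 (2S,3R)-5-bromo-2-[3,5-dimethoxy-4-(triisopropylsilyloxy)phenyl]-7-methoxy-3-[(triisopropylsilyloxy)methyl]-2,3-dihydrobenzofuran, via bromomagnesium phenoxide aldehyde 18 (not isolated), via benzylic alcohol adduct 19 (not isolated)
Conditions: 14 added to 17 (2.5 equiv), THF, −40 → 0 °C; then CF3CO2H (excess), CH2Cl2, −20 → 0 °C, same flask
Reagents that add atoms: none
Why: One equivalent of 17 deprotonates the lactol, the magnesium lactolate opens to the bromomagnesium phenoxide aldehyde 18, and a second equivalent adds to its carbonyl to forge C2–C1'; trifluoroacetic acid then protonates the adduct to diol 19 and ionises its benzylic C2–OH to a cation delocalised into ring C and onto its para oxygen, and the ring-A phenol O1 captures it. The closest known reaction types are aryl Grignard addition to lactols and acid-mediated cyclodehydration of 1-aryl-2-(2-hydroxyaryl)propane-1,3-diol derivatives to trans-2-aryl-2,3-dihydrobenzofurans. Ring B closes in the 5-exo-trig mode, O1 attacking the exocyclic cationic carbon C2. The new stereocentre C2 is set by C3: the aryl group settles trans to the silyloxymethyl group, and because the benzylic C2–O1 bond can re-ionise under the acid, both carbinol epimers of 19 and any cis isomer should drain to the (2S,3R) trans product. The step needs addition to outrun enolisation of the α-aryl aldehyde and O-capture to outrun loss of H3 or attack by outside arenes; the lactol keeps the open aldehyde at a low stationary level in front of excess aryl nucleophile, and the phenol sits five atoms from C2, so ring closure should be much faster than any bimolecular path at low temperature and short acid contact.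

Step 14
Reactants: 20 (2S,3R)-5-bromo-2-[3,5-dimethoxy-4-(triisopropylsilyloxy)phenyl]-7-methoxy-3-[(triisopropylsilyloxy)methyl]-2,3-dihydrobenzofuran; 21 (E)-2-[3-(tert-butyldimethylsilyloxy)prop-1-en-1-yl]-4,4,5,5-tetramethyl-1,3,2-dioxaborolane
Product: 22 (2S,3R)-5-[(E)-3-(tert-butyldimethylsilyloxy)prop-1-en-1-yl]-2-[3,5-dimethoxy-4-(triisopropylsilyloxy)phenyl]-7-methoxy-3-[(triisopropylsilyloxy)methyl]-2,3-dihydrobenzofuran
Conditions: Pd(dppf)Cl2 (5 mol %), K3PO4, THF/H2O, 65 °C
Reagents that add atoms: none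
Why: Suzuki–Miyaura coupling of an unhindered aryl bromide with an alkenyl pinacol boronate proceeds with retention of the E geometry, and any partial loss of the phenolic silyl group under the aqueous base is harmless because all silyl groups are removed next.

Step 15
Reactants: 22 (2S,3R)-5-[(E)-3-(tert-butyldimethylsilyloxy)prop-1-en-1-yl]-2-[3,5-dimethoxy-4-(triisopropylsilyloxy)phenyl]-7-methoxy-3-[(triisopropylsilyloxy)methyl]-2,3-dihydrobenzofuran
Product: 23 4-[(2S,3R)-3-(hydroxymethyl)-5-[(E)-3-hydroxyprop-1-en-1-yl]-7-methoxy-2,3-dihydrobenzofuran-2-yl]-2,6-dimethoxyphenol (target)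
Conditions: Bu4NF (excess), THF, 0 °C → rt
Reagents that add atoms: none
Why: Fluoride-mediated desilylation removes the aryl and both primary silyl ethers in one operation, and at room temperature the resulting phenoxide should not open ring B, so C2 and C3 are kept.

**Compound list**

1 | 5-bromo-2-hydroxy-3-methoxybenzaldehyde | COc1cc(Br)cc(C=O)c1O | starting material
2 | 2-(allyloxy)-5-bromo-3-methoxybenzaldehyde | COc1cc(Br)cc(C=O)c1OCC=C | intermediate
3 | 2-(allyloxy)-5-bromo-1-methoxy-3-(2-methoxyvinyl)benzene (E/Z mixture) | COC=Cc1cc(Br)cc(OC)c1OCC=C | intermediate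
4 | 2-[2-(allyloxy)-5-bromo-3-methoxyphenyl]acetaldehyde | O=CCc1cc(Br)cc(OC)c1OCC=C | intermediate
5 | 2-[2-(allyloxy)-5-bromo-3-methoxyphenyl]acetic acid | OC(=O)Cc1cc(Br)cc(OC)c1OCC=C | intermediate
6 | 2-[2-(allyloxy)-5-bromo-3-methoxyphenyl]acetic pivalic anhydride | CC(C)(C)C(=O)OC(=O)Cc1cc(Br)cc(OC)c1OCC=C | intermediate (not isolated)
7 | (S)-3-{2-[2-(allyloxy)-5-bromo-3-methoxyphenyl]acetyl}-4-benzyloxazolidin-2-one | C=CCOc1c(OC)cc(Br)cc1CC(=O)N1[C@@H](Cc2ccccc2)COC1=O | intermediate
8 | trichlorotitanium (Z)-enolate of 7 | Cl[Ti](Cl)(Cl)O/C(=C\c1cc(Br)cc(OC)c1OCC=C)N1[C@@H](Cc2ccccc2)COC1=O | intermediate (not isolated)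
9 | (S)-3-{(R)-2-[2-(allyloxy)-5-bromo-3-methoxyphenyl]-3-hydroxypropanoyl}-4-benzyloxazolidin-2-one | OC[C@@H](c1cc(Br)cc(OC)c1OCC=C)C(=O)N1[C@@H](Cc2ccccc2)COC1=O | intermediate
10 | (S)-3-{(R)-2-[2-(allyloxy)-5-bromo-3-methoxyphenyl]-3-(triisopropylsilyloxy)propanoyl}-4-benzyloxazolidin-2-one | CC(C)[Si](OC[C@@H](c1cc(Br)cc(OC)c1OCC=C)C(=O)N1[C@@H](Cc2ccccc2)COC1=O)(C(C)C)C(C)C | intermediate
11 | (S)-2-[2-(allyloxy)-5-bromo-3-methoxyphenyl]-3-(triisopropylsilyloxy)propan-1-ol | CC(C)[Si](OC[C@@H](c1cc(Br)cc(OC)c1OCC=C)CO)(C(C)C)C(C)C | intermediate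
12 | (R)-2-[2-(allyloxy)-5-bromo-3-methoxyphenyl]-3-(triisopropylsilyloxy)propanal | CC(C)[Si](OC[C@@H](c1cc(Br)cc(OC)c1OCC=C)C=O)(C(C)C)C(C)C | intermediate
13 | (R)-2-(5-bromo-2-hydroxy-3-methoxyphenyl)-3-(triisopropylsilyloxy)propanal | CC(C)[Si](OC[C@@H](c1cc(Br)cc(OC)c1O)C=O)(C(C)C)C(C)C | intermediate (not isolated)
14 | (3R)-5-bromo-7-methoxy-3-[(triisopropylsilyloxy)methyl]-2,3-dihydrobenzofuran-2-ol (both C2 anomers) | OC1Oc2c(OC)cc(Br)cc2[C@@H]1CO[Si](C(C)C)(C(C)C)C(C)C | intermediate
15 | 4-bromo-2,6-dimethoxyphenol | COc1cc(Br)cc(OC)c1O | starting material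
16 | (4-bromo-2,6-dimethoxyphenoxy)triisopropylsilane | COc1cc(Br)cc(OC)c1O[Si](C(C)C)(C(C)C)C(C)C | intermediate
17 | [3,5-dimethoxy-4-(triisopropylsilyloxy)phenyl]magnesium bromide | COc1cc([Mg]Br)cc(OC)c1O[Si](C(C)C)(C(C)C)C(C)C | intermediate
18 | bromomagnesium 4-bromo-2-methoxy-6-[(R)-1-oxo-3-(triisopropylsilyloxy)propan-2-yl]phenolate | CC(C)[Si](OC[C@@H](c1cc(Br)cc(OC)c1O[Mg]Br)C=O)(C(C)C)C(C)C | intermediate (not isolated)
19 | (2R)-2-(5-bromo-2-hydroxy-3-methoxyphenyl)-1-[3,5-dimethoxy-4-(triisopropylsilyloxy)phenyl]-3-(triisopropylsilyloxy)propan-1-ol (both C1 epimers) | COc1cc(C(O)[C@@H](CO[Si](C(C)C)(C(C)C)C(C)C)c2cc(Br)cc(OC)c2O)cc(OC)c1O[Si](C(C)C)(C(C)C)C(C)C | intermediate (not isolated)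
20 | (2S,3R)-5-bromo-2-[3,5-dimethoxy-4-(triisopropylsilyloxy)phenyl]-7-methoxy-3-[(triisopropylsilyloxy)methyl]-2,3-dihydrobenzofuran | COc1cc([C@H]2Oc3c(OC)cc(Br)cc3[C@@H]2CO[Si](C(C)C)(C(C)C)C(C)C)cc(OC)c1O[Si](C(C)C)(C(C)C)C(C)C | intermediate
21 | (E)-2-[3-(tert-butyldimethylsilyloxy)prop-1-en-1-yl]-4,4,5,5-tetramethyl-1,3,2-dioxaborolane | CC(C)(C)[Si](C)(C)OC/C=C/B1OC(C)(C)C(C)(C)O1 | starting material
22 | (2S,3R)-5-[(E)-3-(tert-butyldimethylsilyloxy)prop-1-en-1-yl]-2-[3,5-dimethoxy-4-(triisopropylsilyloxy)phenyl]-7-methoxy-3-[(triisopropylsilyloxy)methyl]-2,3-dihydrobenzofuran | COc1cc([C@H]2Oc3c(OC)cc(/C=C/CO[Si](C)(C)C(C)(C)C)cc3[C@@H]2CO[Si](C(C)C)(C(C)C)C(C)C)cc(OC)c1O[Si](C(C)C)(C(C)C)C(C)C | intermediate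
23 | 4-[(2S,3R)-3-(hydroxymethyl)-5-[(E)-3-hydroxyprop-1-en-1-yl]-7-methoxy-2,3-dihydrobenzofuran-2-yl]-2,6-dimethoxyphenol | COc1cc([C@H]2Oc3c(OC)cc(/C=C/CO)cc3[C@@H]2CO)cc(OC)c1O | target

**Step count and risks**

Total steps: 15. Longest linear sequence: 13 (steps 1–10, 13, 14, 15); steps 11 and 12 form the ring-C branch.

Steps most likely to fail:

1. Step 13. The basic aryl Grignard reagent may enolise the ring-opened aldehyde or expel silanolate from it before it adds. In the acid phase the C2 cation may lose H3, which erodes C3, or be captured by the arene left from quenched reagent. Fallback: starting from aldehyde 12, whose phenol is still allylated, the non-basic organocerium reagent made from 17 and CeCl3 (THF, −78 °C) should add to give (2R)-2-[2-(allyloxy)-5-bromo-3-methoxyphenyl]-1-[3,5-dimethoxy-4-(triisopropylsilyloxy)phenyl]-3-(triisopropylsilyloxy)propan-1-ol F1 as a mixture of carbinol epimers. Deallylation with Pd(PPh3)4 and morpholine then gives 19, this time isolated and free of reagent-derived arene. Catalytic TsOH in CH2Cl2 at 0 °C closes ring B, and the route is rejoined at 20.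

2. Step 6. TiCl4 may bind the 2-allyloxy-3-methoxy unit and cleave the ether, and the α-aryl β-hydroxy imide may epimerise or undergo retro-aldol loss of formaldehyde, so that C3 is not obtained in pure form. Fallback: starting from acid 5, Fischer esterification gives methyl 2-[2-(allyloxy)-5-bromo-3-methoxyphenyl]acetate F2. NaH and dimethyl carbonate give dimethyl 2-[2-(allyloxy)-5-bromo-3-methoxyphenyl]malonate F3, and LiAlH4 at 0 °C gives the prochiral 2-[2-(allyloxy)-5-bromo-3-methoxyphenyl]propane-1,3-diol F4. Desymmetrising acetylation with vinyl acetate, catalysed by a lipase screened for the required sense of arm selection, gives (R)-2-[2-(allyloxy)-5-bromo-3-methoxyphenyl]-3-hydroxypropyl acetate F5. TIPSOTf and 2,6-lutidine give (S)-2-[2-(allyloxy)-5-bromo-3-methoxyphenyl]-3-(triisopropylsilyloxy)propyl acetate F6, and i-Bu2AlH at −78 °C removes the acetate without silyl migration. The route is rejoined at alcohol 11.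

3. Step 9. The free α-aryl β-silyloxy aldehyde may enolise or eliminate silanol during oxidation, work-up and the wait before deallylation, which would lower the enantiomeric purity at C3. Fallback: starting from alcohol 11, deallylation with Pd(PPh3)4 and morpholine gives (S)-4-bromo-2-[1-hydroxy-3-(triisopropylsilyloxy)propan-2-yl]-6-methoxyphenol F7. Parikh–Doering oxidation (SO3·pyridine, DMSO, i-Pr2NEt, 0 °C) should leave the fully ortho- and para-substituted phenol alone and generate hydroxy aldehyde 13 with the phenol already free, so that it is trapped at once as the hemiacetal. The route is rejoined at lactol 14.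

**Further compounds**

F1 | step 13 | (2R)-2-[2-(allyloxy)-5-bromo-3-methoxyphenyl]-1-[3,5-dimethoxy-4-(triisopropylsilyloxy)phenyl]-3-(triisopropylsilyloxy)propan-1-ol (both C1 epimers) | COc1cc(C(O)[C@@H](CO[Si](C(C)C)(C(C)C)C(C)C)c2cc(Br)cc(OC)c2OCC=C)cc(OC)c1O[Si](C(C)C)(C(C)C)C(C)C
F2 | step 6 | methyl 2-[2-(allyloxy)-5-bromo-3-methoxyphenyl]acetate | COC(=O)Cc1cc(Br)cc(OC)c1OCC=C
F3 | step 6 | dimethyl 2-[2-(allyloxy)-5-bromo-3-methoxyphenyl]malonate | COC(=O)C(C(=O)OC)c1cc(Br)cc(OC)c1OCC=C
F4 | step 6 | 2-[2-(allyloxy)-5-bromo-3-methoxyphenyl]propane-1,3-diol | OCC(CO)c1cc(Br)cc(OC)c1OCC=C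
F5 | step 6 | (R)-2-[2-(allyloxy)-5-bromo-3-methoxyphenyl]-3-hydroxypropyl acetate | OC[C@@H](c1cc(Br)cc(OC)c1OCC=C)COC(C)=O
F6 | step 6 | (S)-2-[2-(allyloxy)-5-bromo-3-methoxyphenyl]-3-(triisopropylsilyloxy)propyl acetate | CC(C)[Si](OC[C@@H](c1cc(Br)cc(OC)c1OCC=C)COC(C)=O)(C(C)C)C(C)C
F7 | step 9 | (S)-4-bromo-2-[1-hydroxy-3-(triisopropylsilyloxy)propan-2-yl]-6-methoxyphenol | CC(C)[Si](OC[C@@H](c1cc(Br)cc(OC)c1O)CO)(C(C)C)C(C)C
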